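**Strategy.** The route cuts the γ-lactone (O, C6, C7, C11, C12; germacrane numbering) at O–C6 and C11–C12, which releases CO2. C11 and C6 are 1,3-related through C7. In the precursor both are electrophilic: an alkenyl bromide at C11 and a 6β-mesylate at C6. Two cathodic electrons reverse the polarity of C11, CO2 is stitched between the two carbons in one cell, and SN2 inversion gives the trans-lactone. The precursor is a ten-membered 1(10)E-cyclodecenone. It comes from a Nozaki–Hiyama ring closure whose 2-bromoallyl unit leaves the alkenyl bromide behind. Nitromethane serves as the C3 carbonyl linchpin. Both carbinol centres (C6, C8) are corrected by inversion.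

Key step: step 16

Remark on the chemistry:
- Numbering: C1/C10 are the epoxide carbons (C10 bears C14H3), C3 is the ketone, C4 bears C15H2OH, C6 bears the lactone O, C8 bears the angelate, C11=C13H2, and C12 is the lactone C=O.
- TBS = tert-butyldimethylsilyl; TBDPS = tert-butyldiphenylsilyl.
- C3 of 17 is assumed to form as a mixture of epimers. This does not matter because step 11 erases the centre.

Step 1
Reactants: 1 geranyl chloride
Product: 2 (4E)-6-chloro-4-methylhex-4-enal
Conditions: O3 (one equivalent, Sudan Red 7B end point), CH2Cl2, −78 °C; Me2S, −78 °C to rt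
Reagents that add atoms: ozone, [O-][O+]=O
Why: Ozonolysis should cleave only the isopropylidene alkene, because the other trisubstituted alkene is deactivated by its allylic chlorine.

Step 2
Reactants: 3 ethyl (triphenylphosphoranylidene)acetate
Product: 4 ethyl bromo(triphenylphosphoranylidene)acetate
Conditions: NBS, CH2Cl2, −20 °C to rt; aq K2CO3 wash
Reagents that add atoms: N-bromosuccinimide, O=C1CCC(=O)N1Br
Why: Electrophilic bromination of a stabilised ylide followed by proton loss to the succinimide anion is the usual way to α-bromo ylides.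

Step 3
Reactants: 2 (4E)-6-chloro-4-methylhex-4-enal; 4 ethyl bromo(triphenylphosphoranylidene)acetate
Product: 6 ethyl (2Z,4S,6E)-4-(anilinooxy)-2-bromo-8-chloro-6-methylocta-2,6-dienoate, via α-aminoxy aldehyde 5 (not isolated)
Conditions: PhNO, D-proline (20 mol %), MeCN, −20 °C; then 4, CH2Cl2, 0 °C to rt
Reagents that add atoms: nitrosobenzene, O=Nc1ccccc1
Why: Proline-catalysed enamine α-aminoxylation sets C8 as S (D-proline, hydrogen-bonded enamine–nitroso transition state), and the labile aldehyde is trapped at once by a Wittig olefination that gives mainly the Z bromoalkene, a geometry of no consequence later.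

Step 4
Reactants: 6 ethyl (2Z,4S,6E)-4-(anilinooxy)-2-bromo-8-chloro-6-methylocta-2,6-dienoate
Product: 7 ethyl (2Z,4S,6E)-2-bromo-8-chloro-4-hydroxy-6-methylocta-2,6-dienoate
Conditions: Cu(OAc)2 (30 mol %), EtOH, rt
Reagents that add atoms: none
Why: Copper-catalysed N–O cleavage of the O-anilino group frees the C8 alcohol under neutral conditions, and the trans relation of ester and C8 across the alkene rules out lactonisation.

Step 5
Reactants: 7 ethyl (2Z,4S,6E)-2-bromo-8-chloro-4-hydroxy-6-methylocta-2,6-dienoate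
Product: 8 ethyl (2Z,4S,6E)-2-bromo-4-(TBSO)-8-chloro-6-methylocta-2,6-dienoate
Conditions: TBSOTf, 2,6-lutidine, CH2Cl2, −78 °C
Reagents that add atoms: tert-butyldimethylsilyl triflate, CC(C)(C)[Si](C)(C)OS(=O)(=O)C(F)(F)F
Why: Silylation with the triflate and a non-nucleophilic base protects O8 without alkylating the base at the allylic chloride.

Step 6
Reactants: 8 ethyl (2Z,4S,6E)-2-bromo-4-(TBSO)-8-chloro-6-methylocta-2,6-dienoate
Product: 9 (2Z,4S,6E)-2-bromo-4-(TBSO)-8-chloro-6-methylocta-2,6-dien-1-ol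
Conditions: i-Bu2AlH (2.2 equiv), CH2Cl2, −78 °C; aq Rochelle salt
Reagents that add atoms: none
Why: 1,2-Reduction of the enoate by diisobutylaluminium hydride gives the 2-bromoallylic alcohol, while alkenyl bromide, allylic chloride and silyl ether are inert at −78 °C.

Step 7
Reactants: 10 allyl alcohol
Product: 11 allyl TBDPS ether
Conditions: TBDPSCl, imidazole, CH2Cl2, rt
Reagents that add atoms: tert-butyldiphenylsilyl chloride, CC(C)(C)[Si](Cl)(c1ccccc1)c1ccccc1
Why: Standard silylation installs the bulky, acid-stable group that later keeps O15 from acting as a nucleophile towards C6.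

Step 8
Reactants: 11 allyl TBDPS ether; 12 (E)-crotonaldehyde
Product: 13 (E)-4-(TBDPSO)but-2-enal
Conditions: second-generation Hoveyda–Grubbs catalyst (2 mol %), 12 (3 equiv), CH2Cl2, 40 °C
Reagents that add atoms: crotonaldehyde (12), C/C=C/C=O
Why: Cross metathesis of an unhindered terminal alkene with an electron-poor enal is selective for the cross product and for the E alkene.

Step 9
Reactants: 13 (E)-4-(TBDPSO)but-2-enal; 14 nitromethane
Product: 16 (2R)-1-(TBDPSO)-4,4-dimethoxy-2-(nitromethyl)butane, via nitro aldehyde 15 (not isolated)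
Conditions: MeNO2 (10 equiv), (S)-α,α-diphenylprolinol trimethylsilyl ether (10 mol %), PhCO2H (20 mol %), MeOH, rt; then HC(OMe)3, p-TsOH (5 mol %), rt
Reagents that add atoms: nitromethane (14), C[N+](=O)[O-]; trimethyl orthoformate, COC(OC)OC
Why: In this iminium-catalysed Michael addition the diphenyl(silyloxy)methyl group of the S catalyst shields one face of the E iminium ion, so nitromethane sets C4 from the open face, and acid-catalysed acetalisation masks the C6 aldehyde in the same flask.

Step 10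
Reactants: 9 (2Z,4S,6E)-2-bromo-4-(TBSO)-8-chloro-6-methylocta-2,6-dien-1-ol; 16 (2R)-1-(TBDPSO)-4,4-dimethoxy-2-(nitromethyl)butane
Product: 17 (2Z,4S,6E,10R)-2-bromo-4-(TBSO)-10-[(TBDPSO)methyl]-12,12-dimethoxy-6-methyl-9-nitrododeca-2,6-dien-1-ol (C9 epimers)
Conditions: Pd2(dba)3·CHCl3 (2.5 mol %), dppe (6 mol %), Cs2CO3, THF, rt
Reagents that add atoms: none
Why: In this Tsuji–Trost allylation zerovalent palladium ionises the primary allylic chloride far faster than it inserts into the hindered alkenyl bromide at rt, and the soft nitronate attacks the unsubstituted allyl terminus through carbon, which makes C2–C3 and keeps the E alkene.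

Step 11
Reactants: 17 (2Z,4S,6E,10R)-2-bromo-4-(TBSO)-10-[(TBDPSO)methyl]-12,12-dimethoxy-6-methyl-9-nitrododeca-2,6-dien-1-ol
Product: 19 (2Z,4S,6E,10S)-2-bromo-4-(TBSO)-10-[(TBDPSO)methyl]-1-hydroxy-12,12-dimethoxy-6-methyldodeca-2,6-dien-9-one, via sodium nitronate 18 (not isolated)
Conditions: NaOMe, MeOH, 0 °C; then TiCl3, NH4OAc, H2O–MeOH (pH about 6), 0 °C to rt
Reagents that add atoms: water, O
Why: In this reductive Nef reaction trivalent titanium reduces the nitronate to the imine, which buffered water hydrolyses to the C3 ketone at a pH that spares acetal, silyl ethers and the C4 centre (its descriptor changes by priority only).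

Step 12
Reactants: 19 (2Z,4S,6E,10S)-2-bromo-4-(TBSO)-10-[(TBDPSO)methyl]-1-hydroxy-12,12-dimethoxy-6-methyldodeca-2,6-dien-9-one
Product: 20 (2Z,4S,6E,10S)-1,2-dibromo-4-(TBSO)-10-[(TBDPSO)methyl]-12,12-dimethoxy-6-methyldodeca-2,6-dien-9-one
Conditions: CBr4, PPh3, CH2Cl2, 0 °C
Reagents that add atoms: carbon tetrabromide, BrC(Br)(Br)Br
Why: The Appel reaction converts the only free (primary allylic) alcohol into the bromide under neutral conditions while the aldehyde is still masked.

Step 13
Reactants: 20 (2Z,4S,6E,10S)-1,2-dibromo-4-(TBSO)-10-[(TBDPSO)methyl]-12,12-dimethoxy-6-methyldodeca-2,6-dien-9-one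
Product: 21 (3S,6E,9S,10Z)-11,12-dibromo-9-(TBSO)-3-[(TBDPSO)methyl]-7-methyl-4-oxododeca-6,10-dienal
Conditions: SiO2, 10 % aq oxalic acid, CH2Cl2, rt
Reagents that add atoms: water, O
Why: Hydrolysis of the unhindered dimethyl acetal on wet acidic silica is mild enough for the allylic bromide, both silyl ethers and the β,γ-unsaturated ketone.

Step 14
Reactants: 21 (3S,6E,9S,10Z)-11,12-dibromo-9-(TBSO)-3-[(TBDPSO)methyl]-7-methyl-4-oxododeca-6,10-dienal
Product: 23 (4S)-11-bromo-6α-hydroxy-8α-(TBSO)-15-(TBDPSO)-12-norgermacra-1(10)E,11(13)-dien-3-one, via allylchromium dichloride 22 (not isolated)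
Conditions: CrCl2 (10 equiv), THF, rt, slow addition of 21 (final 2 mM); aq work-up
Reagents that add atoms: none
Why: In this Nozaki–Hiyama allylation divalent chromium reduces only the allylic C–Br bond, and C7 adds to the aldehyde through a chair-like Zimmerman–Traxler array (6α-OH trans to the 7β-bromovinyl group); allylic strain with the C11 bromine holds H8 in the alkene plane, so C6 approaches anti to the silyloxy group (Felkin–Anh sense, the reason for the 8S centre), and attack on the C3 ketone is excluded because it would need a trans-cycloheptene.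

Step 15
Reactants: 23 (4S)-11-bromo-6α-hydroxy-8α-(TBSO)-15-(TBDPSO)-12-norgermacra-1(10)E,11(13)-dien-3-one
Product: 24 (4S)-11-bromo-6β-(mesyloxy)-8α-(TBSO)-15-(TBDPSO)-12-norgermacra-1(10)E,11(13)-dien-3-one
Conditions: MsOH, PPh3, DIAD, Et3N (0.4 equiv), toluene, 0 to 50 °C
Reagents that add atoms: methanesulfonic acid, CS(=O)(=O)O
Why: In this Mitsunobu reaction with a sulfonic acid as pronucleophile the activated 6α-alcohol is displaced from the rear by mesylate, so the leaving group arrives with the inverted 6β configuration that the key step needs.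

Step 16
Reactants: 24 (4S)-11-bromo-6β-(mesyloxy)-8α-(TBSO)-15-(TBDPSO)-12-norgermacra-1(10)E,11(13)-dien-3-one; 25 carbon dioxide
Product: 27 8α-(TBSO)-15-(TBDPSO)-3-oxogermacra-1(10)E,11(13)-dien-12,6α-olide, via bromomagnesium carboxylate 26 (not isolated)
Conditions: CO2 (1 atm), NiBr2(bpy) (20 mol %), Bu4NBF4, DMF, undivided cell, Pt cathode, Mg anode, constant current, 3 F/mol, 0 °C; then current off, 50 °C
Reagents that add atoms: carbon dioxide (25), O=C=O
Why: Zerovalent nickel made at the cathode inserts into the C11–Br bond only, the alkenylnickel bromide takes up one more electron to become a nucleophilic monovalent alkenylnickel that adds to CO2 (bond C11–C12), and Mg2+ from the anode takes over the carboxylate 26 and frees the catalyst. The closest known reaction types are the nickel-catalysed electrocarboxylation of alkenyl bromides with a sacrificial magnesium anode and the lactonisation of a carboxylate onto a secondary sulfonate, here simply run one after the other in one cell. On warming, one carboxylate oxygen displaces the 6β-mesylate from the rear in a 5-exo-tet closure (bond O–C6) that builds the γ-lactone ring O–C6–C7–C11–C12. C6 is the only stereocentre that changes: SN2 inversion turns 6β-OMs into the 6α-O bond, so the lactone is trans-fused to the ten-membered ring, while C4, C7 and C8 are untouched. The step must distinguish the two C–X bonds and spare the C3 ketone, which is secured because the catalyst works at a mild potential where mesylate, ketone, silyl ethers and the trisubstituted alkene are inert, and because the bulky silyl groups keep O8 and O15 from competing for C6. Holding the cell at 0 °C keeps the material as the hard-to-reduce carboxylate, so the reducible α-methylene lactone appears only after the current is off.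

Step 17
Reactants: 27 8α-(TBSO)-15-(TBDPSO)-3-oxogermacra-1(10)E,11(13)-dien-12,6α-olide
Product: 28 8α-hydroxy-15-(TBDPSO)-3-oxogermacra-1(10)E,11(13)-dien-12,6α-olide
Conditions: HF·pyridine, pyridine, THF, 0 °C
Reagents that add atoms: none
Why: Buffered acidic fluoride removes the TBS ether much faster than the TBDPS ether and leaves the α-methylene lactone and the ketone alone.

Step 18
Reactants: 28 8α-hydroxy-15-(TBDPSO)-3-oxogermacra-1(10)E,11(13)-dien-12,6α-olide; 29 angelic acid
Product: 30 8β-(angeloyloxy)-15-(TBDPSO)-3-oxogermacra-1(10)E,11(13)-dien-12,6α-olide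
Conditions: 29, PPh3, DIAD, toluene, 0 °C to rt
Reagents that add atoms: angelic acid (29), C/C=C(/C)C(=O)O
Why: In this Mitsunobu esterification SN2 attack of angelate on the activated 8α-alcohol inverts C8 to the natural 8β-ester, and the absence of an activated acyl species avoids Z to E isomerisation to the tiglate.

Step 19
Reactants: 30 8β-(angeloyloxy)-15-(TBDPSO)-3-oxogermacra-1(10)E,11(13)-dien-12,6α-olide
Product: 31 8β-(angeloyloxy)-15-hydroxy-3-oxogermacra-1(10)E,11(13)-dien-12,6α-olide
Conditions: HF·pyridine (excess), THF, rt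
Reagents that add atoms: none
Why: Non-basic desilylation frees O15 without β-elimination or epimerisation at C4 of the β-silyloxy ketone.

Step 20
Reactants: 31 8β-(angeloyloxy)-15-hydroxy-3-oxogermacra-1(10)E,11(13)-dien-12,6α-olide
Product: 32 Argophyllone B
Conditions: m-CPBA, NaHCO3, CH2Cl2, 0 °C
Reagents that add atoms: m-chloroperoxybenzoic acid, O=C(OO)c1cccc(Cl)c1
Why: In this Prilezhaev epoxidation only the 1(10) alkene is electron-rich, and because it stands perpendicular to the mean plane of the ten-membered ring only its outer face is open, so syn addition should give the trans (1R,10R) epoxide.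

Compound list
1 | geranyl chloride, (2E)-1-chloro-3,7-dimethylocta-2,6-diene | CC(C)=CCC/C(C)=C/CCl | starting material
2 | (4E)-6-chloro-4-methylhex-4-enal | O=CCC/C(C)=C/CCl | intermediate
3 | ethyl (triphenylphosphoranylidene)acetate | CCOC(=O)C=P(c1ccccc1)(c1ccccc1)c1ccccc1 | starting material
4 | ethyl bromo(triphenylphosphoranylidene)acetate | CCOC(=O)C(Br)=P(c1ccccc1)(c1ccccc1)c1ccccc1 | intermediate
5 | (2S,4E)-2-(anilinooxy)-6-chloro-4-methylhex-4-enal | O=C[C@@H](ONc1ccccc1)C/C(C)=C/CCl | intermediate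
6 | ethyl (2Z,4S,6E)-4-(anilinooxy)-2-bromo-8-chloro-6-methylocta-2,6-dienoate | CCOC(=O)/C(Br)=C/[C@@H](ONc1ccccc1)C/C(C)=C/CCl | intermediate
7 | ethyl (2Z,4S,6E)-2-bromo-8-chloro-4-hydroxy-6-methylocta-2,6-dienoate | CCOC(=O)/C(Br)=C/[C@@H](O)C/C(C)=C/CCl | intermediate
8 | ethyl (2Z,4S,6E)-2-bromo-4-(TBSO)-8-chloro-6-methylocta-2,6-dienoate | CCOC(=O)/C(Br)=C/[C@@H](O[Si](C)(C)C(C)(C)C)C/C(C)=C/CCl | intermediate
9 | (2Z,4S,6E)-2-bromo-4-(TBSO)-8-chloro-6-methylocta-2,6-dien-1-ol | OC/C(Br)=C/[C@@H](O[Si](C)(C)C(C)(C)C)C/C(C)=C/CCl | intermediate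
10 | allyl alcohol | C=CCO | starting material
11 | allyl TBDPS ether | C=CCO[Si](c1ccccc1)(c1ccccc1)C(C)(C)C | intermediate
12 | (E)-crotonaldehyde | C/C=C/C=O | starting material
13 | (E)-4-(TBDPSO)but-2-enal | O=C/C=C/CO[Si](c1ccccc1)(c1ccccc1)C(C)(C)C | intermediate
14 | nitromethane | C[N+](=O)[O-] | starting material
15 | (3R)-3-[(TBDPSO)methyl]-4-nitrobutanal | O=CC[C@@H](CO[Si](c1ccccc1)(c1ccccc1)C(C)(C)C)C[N+](=O)[O-] | intermediate
16 | (2R)-1-(TBDPSO)-4,4-dimethoxy-2-(nitromethyl)butane | COC(OC)C[C@@H](CO[Si](c1ccccc1)(c1ccccc1)C(C)(C)C)C[N+](=O)[O-] | intermediate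
17 | (2Z,4S,6E,10R)-9-nitro alcohol, C9 (germacrane C3) epimers | OC/C(Br)=C/[C@@H](O[Si](C)(C)C(C)(C)C)C/C(C)=C/CC([N+](=O)[O-])[C@H](CO[Si](c1ccccc1)(c1ccccc1)C(C)(C)C)CC(OC)OC | intermediate
18 | sodium nitronate of 17 | OC/C(Br)=C/[C@@H](O[Si](C)(C)C(C)(C)C)C/C(C)=C/CC(=[N+]([O-])[O-])[C@H](CO[Si](c1ccccc1)(c1ccccc1)C(C)(C)C)CC(OC)OC.[Na+] | intermediate
19 | (2Z,4S,6E,10S)-hydroxy ketone acetal | OC/C(Br)=C/[C@@H](O[Si](C)(C)C(C)(C)C)C/C(C)=C/CC(=O)[C@H](CO[Si](c1ccccc1)(c1ccccc1)C(C)(C)C)CC(OC)OC | intermediate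
20 | (2Z,4S,6E,10S)-allylic bromide ketone acetal | BrC/C(Br)=C/[C@@H](O[Si](C)(C)C(C)(C)C)C/C(C)=C/CC(=O)[C@H](CO[Si](c1ccccc1)(c1ccccc1)C(C)(C)C)CC(OC)OC | intermediate
21 | (3S,6E,9S,10Z)-11,12-dibromo keto aldehyde | BrC/C(Br)=C/[C@@H](O[Si](C)(C)C(C)(C)C)C/C(C)=C/CC(=O)[C@H](CO[Si](c1ccccc1)(c1ccccc1)C(C)(C)C)CC=O | intermediate
22 | allylchromium dichloride from 21 | Cl[Cr](Cl)C/C(Br)=C/[C@@H](O[Si](C)(C)C(C)(C)C)C/C(C)=C/CC(=O)[C@H](CO[Si](c1ccccc1)(c1ccccc1)C(C)(C)C)CC=O | intermediate
23 | macrocyclic 6α-alcohol (4S, 7β-(1-bromovinyl), 8α-OTBS, 1(10)E) | O[C@@H]1C[C@@H](CO[Si](c2ccccc2)(c2ccccc2)C(C)(C)C)C(=O)C/C=C(\C)C[C@H](O[Si](C)(C)C(C)(C)C)[C@H]1C(Br)=C | intermediate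
24 | macrocyclic 6β-mesylate (other centres as in 23) | CS(=O)(=O)O[C@H]1C[C@@H](CO[Si](c2ccccc2)(c2ccccc2)C(C)(C)C)C(=O)C/C=C(\C)C[C@H](O[Si](C)(C)C(C)(C)C)[C@H]1C(Br)=C | intermediate
25 | carbon dioxide | O=C=O | starting material
26 | bromomagnesium 6β-(mesyloxy)germacra-1(10),11(13)-dien-12-oate | CS(=O)(=O)O[C@H]1C[C@@H](CO[Si](c2ccccc2)(c2ccccc2)C(C)(C)C)C(=O)C/C=C(\C)C[C@H](O[Si](C)(C)C(C)(C)C)[C@H]1C(=C)C(=O)[O-].[Mg+2].[Br-] | intermediate
27 | 8α-(TBSO)-15-(TBDPSO)-3-oxogermacra-1(10)E,11(13)-dien-12,6α-olide | C=C1C(=O)O[C@@H]2C[C@@H](CO[Si](c3ccccc3)(c3ccccc3)C(C)(C)C)C(=O)C/C=C(\C)C[C@H](O[Si](C)(C)C(C)(C)C)[C@@H]12 | intermediate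
28 | 8α-hydroxy-15-(TBDPSO)-3-oxogermacra-1(10)E,11(13)-dien-12,6α-olide | C=C1C(=O)O[C@@H]2C[C@@H](CO[Si](c3ccccc3)(c3ccccc3)C(C)(C)C)C(=O)C/C=C(\C)C[C@H](O)[C@@H]12 | intermediate
29 | angelic acid, (Z)-2-methylbut-2-enoic acid | C/C=C(/C)C(=O)O | starting material
30 | 8β-(angeloyloxy)-15-(TBDPSO)-3-oxogermacra-1(10)E,11(13)-dien-12,6α-olide | C=C1C(=O)O[C@@H]2C[C@@H](CO[Si](c3ccccc3)(c3ccccc3)C(C)(C)C)C(=O)C/C=C(\C)C[C@@H](OC(=O)/C(C)=C\C)[C@@H]12 | intermediate
31 | 8β-(angeloyloxy)-15-hydroxy-3-oxogermacra-1(10)E,11(13)-dien-12,6α-olide | C=C1C(=O)O[C@@H]2C[C@@H](CO)C(=O)C/C=C(\C)C[C@@H](OC(=O)/C(C)=C\C)[C@@H]12 | intermediate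
32 | Argophyllone B | C=C1C(=O)O[C@@H]2C[C@@H](CO)C(=O)C[C@H]3O[C@]3(C)C[C@@H](OC(=O)/C(C)=C\C)[C@@H]12 | target

Total step count: 20. Longest linear sequence: 16 steps (1, 3–6, 10–20).

Steps most likely to fail

Step 16. The alkenylnickel may be protonated instead of carboxylated (loss of bromine). Methanesulfonic acid may also be lost towards a C6=C7 diene before the carboxylate closes the ring. The fallback replaces the reductive C–C bond formation with a redox-neutral one. It sets out from 24. Miyaura borylation (PdCl2(dppf), B2pin2, KOPh, toluene, 50 °C) would give the alkenyl pinacolboronate F1. Copper-catalysed carboxylation of this boronic ester ((IPr)CuCl, CsF, CO2 1 atm, DMF) and lactonisation onto the mesylate in the same flask would rejoin the route at 27.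

Step 14. Oligomerisation may outrun closure of the ten-membered ring, or the facial selectivity at C7 relative to C8 may be poor. The fallback makes C6–C7 between two molecules and closes the ring at C2–C3 instead. It sets out from 9 and from aldehyde 15, which is isolated this time.
- An Appel reaction on 9 would give the allylic bromide F2.
- An indium-mediated Barbier reaction of F2 with 15 (In, THF–H2O, rt) spares the nitro group and the allylic chloride. It would give the homoallylic alcohol F3 with the same anti, Felkin–Anh sense.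
- An intramolecular Tsuji–Trost reaction (conditions of step 10, high dilution) would give the macrocyclic nitro alcohol F4.
- The reductive Nef reaction of step 11 would rejoin the route at 23.

Step 15. The hindered, activated 6α-alcohol may eliminate, or transannular hemiketal formation with the C3 ketone may block its activation. The fallback separates inversion from sulfonylation and sets out from 23.
- A Mitsunobu reaction with 4-nitrobenzoic acid would give the inverted 4-nitrobenzoate F5.
- Methanolysis (K2CO3, MeOH, 0 °C) would give the 6β-alcohol F6.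
- Ordinary mesylation with retention (MsCl, Et3N, CH2Cl2, −20 °C) would rejoin the route at 24.

Further compounds
F1 | step 16 | 6β-mesylate with a C11 pinacolboronate in place of bromine | CS(=O)(=O)O[C@H]1C[C@@H](CO[Si](c2ccccc2)(c2ccccc2)C(C)(C)C)C(=O)C/C=C(\C)C[C@H](O[Si](C)(C)C(C)(C)C)[C@H]1C(=C)B1OC(C)(C)C(C)(C)O1
F2 | step 14 | (2Z,4S,6E)-1,2-dibromo-4-(TBSO)-8-chloro-6-methylocta-2,6-diene | BrC/C(Br)=C/[C@@H](O[Si](C)(C)C(C)(C)C)C/C(C)=C/CCl
F3 | step 14 | acyclic homoallylic alcohol (C6–C7 made, C2–C3 open) | O[C@H](C[C@@H](CO[Si](c1ccccc1)(c1ccccc1)C(C)(C)C)C[N+](=O)[O-])[C@H](C(Br)=C)[C@@H](O[Si](C)(C)C(C)(C)C)C/C(C)=C/CCl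
F4 | step 14 | macrocyclic 3-nitro 6α-alcohol (C3 epimers) | O[C@@H]1C[C@@H](CO[Si](c2ccccc2)(c2ccccc2)C(C)(C)C)C([N+](=O)[O-])C/C=C(\C)C[C@H](O[Si](C)(C)C(C)(C)C)[C@H]1C(Br)=C
F5 | step 15 | macrocyclic 6β-(4-nitrobenzoate) | O=C(O[C@H]1C[C@@H](CO[Si](c2ccccc2)(c2ccccc2)C(C)(C)C)C(=O)C/C=C(\C)C[C@H](O[Si](C)(C)C(C)(C)C)[C@H]1C(Br)=C)c1ccc(cc1)[N+](=O)[O-]
F6 | step 15 | macrocyclic 6β-alcohol | O[C@H]1C[C@@H](CO[Si](c2ccccc2)(c2ccccc2)C(C)(C)C)C(=O)C/C=C(\C)C[C@H](O[Si](C)(C)C(C)(C)C)[C@H]1C(Br)=C
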